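**The plan.** I watch the rate first. A solid reagent feeds a partner into solution, and three flasks differ in what is fed slowly.

| flask | starting material | second substrate | third substrate | solid reagent | remark | time |
|---|---|---|---|---|---|---|
| alpha | 0.20 M | 0.20 M | 0.20 M | 0.40 M | run made earlier |  |
| delta | 0.20 M | 0.20 M | 0.20 M | 0.27 M | run made earlier |  |
| beta | 0.20 M | 0.20 M | 0.20 M | 0.60 M | run made earlier |  |
| theta | 0.20 M | 0.40 M | 0.20 M | 0.40 M | run made earlier |  |
| blue | 0.20 M (fed, over 10 min) | 0.200 M | 0.200 M | 0.400 M | all else is in the flask from the start; the feed brings no volume worth counting | 50 min |
| teal | 0.20 M | 0.200 M | 0.200 M (fed, over 10 min) | 0.400 M | all else is in the flask from the start; the feed brings no volume worth counting | 50 min |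
| grey | 0.20 M | 0.200 M | 0.200 M | 0.400 M | everything together at the start | 50 min |

- alpha (time / min: target / %, starting material / %): 4.00: 16, 82; 8.00: 32, 64; 12.0: 48, 50; 15.0: 58, 42; 20.0: 65, 34; 25.0: 69, 31; 30.0: 73, 28
- delta (time / min: target / %, starting material / %): 2.00: 6, 92; 6.00: 24, 72; 12.0: 42, 58; 15.0: 44, 52; 25.0: 46, 53; 30.0: 45, 54; 40.0: 48, 52
- beta (time / min: target / %, starting material / %): 3.00: 10, 90; 5.00: 19, 82; 8.00: 35, 65; 12.0: 46, 55; 15.0: 60, 40; 25.0: 83, 18; 40.0: 94, 5
- theta (time / min: target / %, starting material / %): 4.00: 14, 86; 10.0: 39, 60; 20.0: 58, 42; 30.0: 60, 43; 40.0: 61, 41

(standard deviation of a reading: 1.5 percentage points)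

- solid, in amounts per volume of the solution: solid reagent
- on the list of suspects stand: starting material + partner -> target; second substrate + partner -> second product; third substrate + partner -> third product; second substrate <-> dormant form; solid reagent <-> partner
- at the start none of the solid reagent is in solution

- the flask that comes out highest in amount of target, in percent of the starting material charged, or "all alike" when all lie within 1.5 percentage points (blue / teal / grey / all alike)
- target at the end, in percent of the starting material charged, blue
- target at the end, in percent of the starting material charged, teal
- target at the end, in percent of the starting material charged, grey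

**Early rate.** By the readings, target forms on average at 0.00800 M min⁻¹ up to 8.00 min in alpha, 0.00800 M min⁻¹ up to 6.00 min in delta and 0.00875 M min⁻¹ up to 8.00 min in beta, though the solid charge runs from 0.27 M to 0.60 M. So in these runs the early rate stays close across that range of solid.

**The slowing.** From 25.0 min to 30.0 min, alpha's rate reads 0.00160 M min⁻¹, lower by a factor of 5.00. Delta stands near 48 % at 40.0 min with 52 % of starting material unused, while beta, with more solid, reaches 94 %. So delta stops lower than beta's last reading, and I take the solid as the limiting reagent in delta.

**The share.** Each partner molecule meets a fork: starting material, second substrate or third substrate. I add up those forks as target made per solid charged, the solid share 35.6 %, a reading from delta's last point. If that share holds when the solid alone moves, grey gets 71.1 %. Grey is alpha's recipe, and alpha's last reading stands at 73 %. Over the 10 min of feed, blue holds starting material back from the partner and teal holds third substrate back, so I guess teal above grey and blue below, without a size.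

**The forecast.** It says 70 % for blue, 83 % for teal and 77 % for grey, with teal highest, noting “Alpha still creeps upward”. On grey it stands 5.9 percentage points above my figure.

**The result.** Blue gives 65.8 %, teal 73.5 % and grey 70.9 %, so teal is highest.

    starting material + partner → target (k = 0.0130 L mol⁻¹ s⁻¹)
    second substrate + partner → second product (k = 0.0140 L mol⁻¹ s⁻¹)
    third substrate + partner → third product (k = 0.0210 L mol⁻¹ s⁻¹)
    second substrate ⇌ dormant form (K = 1.40, k = 0.0220 s⁻¹)
    solid reagent ⇌ partner, rate k5*(cs5 - [partner]) while solid is left; crystals form when [partner] > cs5 (solubility = 0.110 M, k = 0.0130 s⁻¹)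

**The fork.** In grey as charged, the partner's half-life by third substrate alone is 2.8 min, shorter than the 4.4 min by starting material alone. So in grey as charged third substrate takes the partner 1.62 times as fast as starting material does. The solid share comes to 35.4 % in grey and 36.8 % in teal. Carried to the teal-like flask with 0.16 M of solid reagent, my delta share gives 28.4 %, and that flask holds 35.3 % of target.

The data come from a simulation with constants of no real substance.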